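**Analysis of the target**

Target 24 is an isoflavone. Its 4H-chromen-4-one core consists of benzo ring A, which carries a methoxy group at C7, and pyranone ring C. C3 of ring C is bonded to C1' of ring B. Ring B is the benzo ring of a 2,2-dimethyl-2H-chromene: pyran ring D is fused across C3'–C4' with its oxygen on C4', and C2' bears a methoxy group. The molecule has no stereocentre, and the C3–C1' axis, with one ortho neighbour on each side, is not configurationally stable, so no stereochemical question arises. Two groups are sensitive. C2 of ring C is a Michael acceptor, so hydroxide and alkoxides can open the pyranone. The ring D double bond is an electron-rich styrene that is easily protonated, halogenated or oxidised. The difficulty is twofold. Ring B is a 1,2,3,4-tetrasubstituted benzene whose substituents must stand in the order aryl, oxygen, carbon, oxygen. The C3–C1' bond joins two electron-rich sp2 carbons, one next to the C4 carbonyl and the other next to the C2' oxygen. The strategy rests on the fact that C2 carries only hydrogen while C2' carries oxygen. A carboxyl carbon on C2 bound to the C2' oxygen closes a six-membered ring through C2, C3, C1' and C2', and so holds C3–H against C1'. The carboxyl carbon is removed afterwards and the tether oxygen stays as the methoxy oxygen.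

**Retrosynthetic reasoning**

Target 24 to acid 23. The C2–H bond is replaced by a C2–carboxyl bond. Chromone-2-carboxylic acids lose their carboxyl carbon on heating, so this cut costs one reliable step and gives C2 a handle. The forward step is a protodecarboxylation that the ring D olefin must survive.

Acid 23 to lactone 20. Ester 22 is the protected form of 23. In 22 the C2 ester carbon and the C2' methyl ether oxygen are reconnected through an acyl–oxygen bond, which gives the pentacyclic lactone 20. Forward, methanolysis of this activated aryl ester should release phenol 21, whose methylation gives 22. Saponification then gives 23.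

Lactone 20 to ester 19. The C3–C1' bond is cut here because in 20 it lies inside a six-membered ring. A hindered intermolecular coupling thus becomes a ring closure between the C–I carbon of ring B and the unfunctionalised C3–H. Neither a halide nor a boron group is needed on the chromone. The forward step is a palladium-catalysed intramolecular direct arylation.

Ester 19 to acid 5 and iodophenol 17. The ester C–O bond is the obvious convergent cut. The forward step is an acylation of a hindered phenol through acid chloride 18.

Iodophenol 17 to chromenol 13. The C6–I bond is cut. Electrophilic iodination of 13 could go ortho or para to the hydroxyl group, so the iodine is placed by directed ortho-lithiation of acetal ether 14 through aryllithium 15. The iodide 16 formed in this way is then unmasked to 17. An acetal ether was preferred to an O-aryl carbamate as the directing group. It leaves under mild acid, whereas a carbamate flanked by two ortho substituents is hard to hydrolyse.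

Chromenol 13 to ketone 9. The aromatic ring is traced back to a cyclohexenone. This avoids the regiochemical ambiguity of building the pyran on a resorcinol. Forward, α-selenenylation to 10, oxidation to selenoxide 11, syn-elimination to dienone 12 and tautomerisation should give 13.

Ketone 9 to diketone 6 and enal 7. The O–CMe2 bond and the bond from the ring carbon to the olefinic CH are cut together. Forward, Knoevenagel condensation to oxatriene 8 and 6π-electrocyclisation build ring D with the angular fusion fixed.

Acid 5 to acetophenone 1 and oxalate 2. The O1–C2 and C2–C3 bonds of ring C are cut. Forward, Claisen condensation gives diketo ester 3, cyclodehydration gives ester 4, and hydrolysis gives 5 in one operation.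

**Alternatives that were turned down**

Alternative 1: The cut lies inside ring D, and ring B is carried as a cyclohexenone that is aromatised only after it has been attached to the chromone.
- Key step: a cyclic 1,3-diketone condenses with the five-carbon enal, and the 1-oxatriene closes to bicyclic ketone A1. A1 is the same substance as compound 9.
- For: the pyran is placed angularly without ambiguity. The ketone carbon of A1 is the future C2' with its oxygen in place, and the α-carbon is the future C1'. The C3–C1' bond could therefore be made by palladium-catalysed α-arylation of the enolate of A1 with 3-iodo-7-methoxy-4H-chromen-4-one A2. This would give α-aryl ketone A3, and dehydrogenation and O-methylation would finish the synthesis. On paper this takes six or seven steps and needs no tether, no directed metalation and no decarboxylation. On step count it is stronger than the chosen route.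
- Against: the key step solves the easy part. The hard bond is left to an α-arylation that needs a strong base in the presence of A2, whose C2 adds enolates and alkoxides with ring opening. The nucleophile is a hindered cross-conjugated enolate. A3 would then have to be dehydrogenated late, next to the chromone and the ring D olefin.
- Comparison: the chosen route uses the same annulation as its step 2 but aromatises at once on a small intermediate. It forms C3–C1' with carbonate as the only base, at a site fixed by ring geometry.

Alternative 2: Ring B is taken apart completely, at C1'–C2', C2'–C3' and C4'–C5'.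
- Key step: irradiation of diazoketone A4 triggers a Wolff rearrangement to a chromonyl vinylketene. This adds siloxyalkyne A5 in a [2+2] sense. The vinylcyclobutenone opens by 4π-electrocyclisation, and 6π-closure with tautomerisation gives phenol A6, with hydroxyl at C2', prenyl at C3' and silyloxy at C4'.
- For: the substitution pattern of ring B follows from the connectivity of the two components, without any directing group. On ring B regiochemistry this is stronger than the lithiation of the chosen route. The C3–C1' bond exists from the start as a simple C3–vinyl bond. The two ring B oxygens emerge differentiated.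
- Against: A5 needs ynolate chemistry, and A4 needs a diazo transfer on a base-sensitive chromone. The chromone absorbs where the diazoketone is photolysed, and its C2=C3 bond undergoes photocycloaddition. After the key step, methylation, desilylation and oxidative cyclisation of the ortho-prenylphenol to ring D are still required.
- Comparison: the sequence is longer and depends on photochemistry. The chosen route offers ordinary reagents, a thermal catalytic key step and a ring D that is complete before the fragments are joined.

Alternative 3: Ring C is cut at C3–C4 and O1–C2.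
- Key step: [Cp*RhCl2]2 (trivalent rhodium) with Cu(OAc)2 (divalent copper) as oxidant activates the aldehyde C–H bond of 2-hydroxy-4-methoxybenzaldehyde A7. Silylalkyne A8 inserts, and C–O reductive elimination gives 2-silyl isoflavone A9. Protodesilylation of A9 would give the target.
- For: A8 would come from the same ring B aryl iodide by a Sonogashira coupling. The aryl–carbon bond is then made at an unhindered sp carbon, and ring C is built last, so no chromone is exposed to base. Three steps lead from the aryl iodide to the target, against five in the chosen route. This is the strongest alternative on step economy.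
- Against: the product is correct only if silicon ends next to rhodium during insertion. With an electron-rich ortho-alkoxy aryl group on the other alkyne carbon this is not assured, and the other sense gives the 2-aryl isomer. Silylalkynes insert slowly and can lose silicon under the copper acetate conditions. The acylrhodium intermediate can decarbonylate. The stoichiometric oxidant meets the electron-rich ring D olefin.
- Comparison: the chosen route is longer, but its tether can deliver only the 3-aryl product, and its ring C comes from a classical condensation.

Key step: step 9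

Remark on the chemistry: the target is achiral. Selenide 10 is racemic and selenoxide 11 is a mixture of stereoisomers; both stereogenic elements disappear in step 4.

**Route**

Step 1
Reactants: 1 2-hydroxy-4-methoxyacetophenone; 2 diethyl oxalate
Product: 5 7-methoxy-4-oxo-4H-chromene-2-carboxylic acid, via diketo ester 3 (not isolated), via ethyl chromone-2-carboxylate 4 (not isolated)
Conditions: NaOEt, EtOH, reflux; then conc. HCl, AcOH, reflux
Reagents that add atoms: water, O
Why: Claisen condensation of the methyl ketone enolate with the oxalate gives the 2,4-dioxobutanoate; acid closes the pyranone by cyclodehydration and hydrolyses the ester. This is the classical preparation of chromone-2-carboxylic acids.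

Step 2
Reactants: 6 cyclohexane-1,3-dione; 7 3-methylbut-2-enal
Product: 9 2,2-dimethyl-7,8-dihydro-2H-chromen-5(6H)-one, via 1-oxatriene 8 (not isolated)
Conditions: ethylenediammonium diacetate (10 mol %), MeOH, rt
Reagents that add atoms: none
Why: Knoevenagel condensation followed by 6π-oxa-electrocyclisation of the dienone should give the 2H-pyran. The fusion is angular by construction.

Step 3
Reactants: 9 2,2-dimethyl-7,8-dihydro-2H-chromen-5(6H)-one
Product: 10 2,2-dimethyl-6-(phenylselanyl)-7,8-dihydro-2H-chromen-5(6H)-one (racemic)
Conditions: LiN(iPr)2, THF, −78 °C; PhSeCl, −78 °C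
Reagents that add atoms: benzeneselenenyl chloride, Cl[Se]c1ccccc1
Why: Kinetic deprotonation of a vinylogous ester occurs at the α'-carbon C6, and the enolate is selenenylated there. The new stereocentre at C6 is formed as a racemate and is destroyed in step 4.

Step 4
Reactants: 10 2,2-dimethyl-6-(phenylselanyl)-7,8-dihydro-2H-chromen-5(6H)-one
Product: 13 2,2-dimethyl-2H-chromen-5-ol, via selenoxide 11 (not isolated), via cross-conjugated dienone 12 (not isolated)
Conditions: mCPBA (1 equiv), CH2Cl2, −78 °C; iPr2NH, −78 °C → rt
Reagents that add atoms: none
Why: Selenoxide syn-elimination towards C7 gives the 2,5-dienone, which tautomerises to the phenol. One equivalent of peracid at low temperature spares the ring D olefin, and the amine intercepts the selenenic acid.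

Step 5
Reactants: 13 2,2-dimethyl-2H-chromen-5-ol
Product: 14 5-(methoxymethoxy)-2,2-dimethyl-2H-chromene
Conditions: MOMCl, iPr2NEt, CH2Cl2, 0 °C → rt
Reagents that add atoms: chloromethyl methyl ether, COCCl
Why: O-alkylation of the phenol gives the acetal ether. This group serves both as protection and as the chelating director for the lithiation.

Step 6
Reactants: 14 5-(methoxymethoxy)-2,2-dimethyl-2H-chromene
Product: 16 6-iodo-5-(methoxymethoxy)-2,2-dimethyl-2H-chromene, via C6 aryllithium 15 (not isolated)
Conditions: n-BuLi, TMEDA, Et2O, 0 °C; I2, THF, −78 °C → rt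
Reagents that add atoms: iodine, II
Why: Directed ortho-metalation: the acetal oxygens chelate lithium and deliver the base to C6, the only free carbon ortho to the directing group. The ring oxygen is a weak director because it is flanked by the quaternary CMe2 carbon. Iodine quenches the aryllithium.

Step 7
Reactants: 16 6-iodo-5-(methoxymethoxy)-2,2-dimethyl-2H-chromene
Product: 17 6-iodo-2,2-dimethyl-2H-chromen-5-ol
Conditions: conc. HCl (cat.), MeOH, 40 °C
Reagents that add atoms: none
Why: Acid-catalysed transacetalisation removes the methoxymethyl group under conditions mild enough for the aryl iodide and the chromene olefin.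

Step 8
Reactants: 5 7-methoxy-4-oxo-4H-chromene-2-carboxylic acid; 17 6-iodo-2,2-dimethyl-2H-chromen-5-ol
Product: 19 6-iodo-2,2-dimethyl-2H-chromen-5-yl 7-methoxy-4-oxo-4H-chromene-2-carboxylate, via acid chloride 18 (not isolated)
Conditions: (COCl)2, DMF (cat.), CH2Cl2, 0 °C → rt; then 17, Et3N, DMAP (cat.), CH2Cl2, 0 °C → rt
Reagents that add atoms: none
Why: Acylation of a phenol by an acid chloride with nucleophilic catalysis. The acyl chloride and DMAP overcome the hindrance of the doubly ortho-substituted phenol.

Step 9
Reactants: 19 6-iodo-2,2-dimethyl-2H-chromen-5-yl 7-methoxy-4-oxo-4H-chromene-2-carboxylate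
Product: 20 pentacyclic lactone (7-methoxychromone whose C2 carboxyl is esterified to O5 of the 2,2-dimethyl-2H-chromene; chromene C6 bonded to chromone C3)
Conditions: Pd(OAc)2 (10 mol %), PCy3·HBF4 (20 mol %), PivOH (30 mol %), K2CO3, Ag2CO3, DMA, 110 °C
Reagents that add atoms: none
Why: Pd(OAc)2 is reduced by the phosphine to zerovalent palladium, which inserts into the C–I bond of ring B; Ag2CO3 removes iodide, which would otherwise inhibit the catalyst, and leaves an arylpalladium pivalate. After rotation of the ester into its s-cis form, pivalate-assisted concerted metalation–deprotonation of chromone C3–H gives a seven-membered palladacycle, and C–C reductive elimination forms C3–C1' and closes the lactone. The closest known reaction type is the palladium-catalysed intramolecular direct arylation of ester-tethered aryl halides to biaryl lactones and of 4-aryloxycoumarins at their enone α-C–H. The six-membered ring closes by reductive elimination with C2 and C3 both as ring members, that is, endo with respect to the C2=C3 bond. No stereocentre is formed. The step needs C3–H palladation to win over 5-exo insertion of C2=C3 into the aryl–palladium bond, over hydrodeiodination and over cleavage of the activated aryl ester. The tether lets only C3–H reach C1' in a six-membered ring, insertion at the fully substituted C2 would have to build a spiro quaternary centre, and anhydrous carbonate keeps the ester intact.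

Step 10
Reactants: 20 pentacyclic lactone
Product: 22 methyl 7-methoxy-3-(5-methoxy-2,2-dimethyl-2H-chromen-6-yl)-4-oxo-4H-chromene-2-carboxylate, via hydroxy methyl ester 21 (not isolated)
Conditions: K2CO3, MeOH–THF, 0 °C → rt; then MeI, 40 °C
Reagents that add atoms: methanol, CO; iodomethane, CI
Why: Transesterification of an activated aryl ester: methoxide opens the lactone at the acyl carbon and releases the C2' phenoxide, which is O-methylated in a Williamson reaction before it can close back.

Step 11
Reactants: 22 methyl 7-methoxy-3-(5-methoxy-2,2-dimethyl-2H-chromen-6-yl)-4-oxo-4H-chromene-2-carboxylate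
Product: 23 7-methoxy-3-(5-methoxy-2,2-dimethyl-2H-chromen-6-yl)-4-oxo-4H-chromene-2-carboxylic acid
Conditions: LiOH, THF–H2O, 0 °C → rt; then 1 M HCl
Reagents that add atoms: lithium hydroxide (aqueous), [Li+].[OH-]
Why: Saponification. Chromone-2-carboxylates are activated esters that hydrolyse near room temperature, and the carboxylate formed deactivates C2 towards further hydroxide attack.

Step 12
Reactants: 23 7-methoxy-3-(5-methoxy-2,2-dimethyl-2H-chromen-6-yl)-4-oxo-4H-chromene-2-carboxylic acid
Product: 24 7-methoxy-3-(5-methoxy-2,2-dimethyl-2H-chromen-6-yl)-4H-chromen-4-one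
Conditions: Cu2O (10 mol %), 1,10-phenanthroline (20 mol %), NMP–quinoline, 170 °C
Reagents that add atoms: none
Why: Copper-catalysed protodecarboxylation. The carboxylate sits on an sp2 carbon α to the ring oxygen and ortho to the twisted C3 aryl group, and both features ease loss of carbon dioxide. The temperature is below that at which 2,2-dimethylchromenes are routinely formed by thermal rearrangement.

**Compound list**

1 | 2-hydroxy-4-methoxyacetophenone | CC(=O)c1ccc(OC)cc1O | starting material
2 | diethyl oxalate | CCOC(=O)C(=O)OCC | starting material
3 | ethyl 4-(2-hydroxy-4-methoxyphenyl)-2,4-dioxobutanoate | CCOC(=O)C(=O)CC(=O)c1ccc(OC)cc1O | intermediate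
4 | ethyl 7-methoxy-4-oxo-4H-chromene-2-carboxylate | CCOC(=O)c1cc(=O)c2ccc(OC)cc2o1 | intermediate
5 | 7-methoxy-4-oxo-4H-chromene-2-carboxylic acid | COc1ccc2c(=O)cc(C(=O)O)oc2c1 | intermediate
6 | cyclohexane-1,3-dione | O=C1CCCC(=O)C1 | starting material
7 | 3-methylbut-2-enal | CC(C)=CC=O | starting material
8 | 2-(3-methylbut-2-en-1-ylidene)cyclohexane-1,3-dione | CC(C)=CC=C1C(=O)CCCC1=O | intermediate
9 | 2,2-dimethyl-7,8-dihydro-2H-chromen-5(6H)-one | CC1(C)C=CC2=C(CCCC2=O)O1 | intermediate
10 | 2,2-dimethyl-6-(phenylselanyl)-7,8-dihydro-2H-chromen-5(6H)-one (racemic) | CC1(C)C=CC2=C(CCC([Se]c3ccccc3)C2=O)O1 | intermediate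
11 | 2,2-dimethyl-6-(phenylseleninyl)-7,8-dihydro-2H-chromen-5(6H)-one (mixture of stereoisomers) | CC1(C)C=CC2=C(CCC([Se](=O)c3ccccc3)C2=O)O1 | intermediate
12 | 2,2-dimethyl-2H-chromen-5(8H)-one | CC1(C)C=CC2=C(CC=CC2=O)O1 | intermediate
13 | 2,2-dimethyl-2H-chromen-5-ol | CC1(C)C=Cc2c(O)cccc2O1 | intermediate
14 | 5-(methoxymethoxy)-2,2-dimethyl-2H-chromene | COCOc1cccc2OC(C)(C)C=Cc12 | intermediate
15 | [5-(methoxymethoxy)-2,2-dimethyl-2H-chromen-6-yl]lithium | [Li]c1ccc2OC(C)(C)C=Cc2c1OCOC | intermediate
16 | 6-iodo-5-(methoxymethoxy)-2,2-dimethyl-2H-chromene | COCOc1c(I)ccc2OC(C)(C)C=Cc12 | intermediate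
17 | 6-iodo-2,2-dimethyl-2H-chromen-5-ol | Oc1c(I)ccc2OC(C)(C)C=Cc12 | intermediate
18 | 7-methoxy-4-oxo-4H-chromene-2-carbonyl chloride | COc1ccc2c(=O)cc(C(=O)Cl)oc2c1 | intermediate
19 | 6-iodo-2,2-dimethyl-2H-chromen-5-yl 7-methoxy-4-oxo-4H-chromene-2-carboxylate | COc1ccc2c(=O)cc(C(=O)Oc3c(I)ccc4OC(C)(C)C=Cc34)oc2c1 | intermediate
20 | pentacyclic lactone: 7-methoxychromone with its C2 carboxyl esterified to O5 of a 2,2-dimethyl-2H-chromene whose C6 is bonded to chromone C3 | COc1ccc2c(c1)oc1c(c2=O)-c2ccc3OC(C)(C)C=Cc3c2OC1=O | intermediate
21 | methyl 3-(5-hydroxy-2,2-dimethyl-2H-chromen-6-yl)-7-methoxy-4-oxo-4H-chromene-2-carboxylate | COC(=O)c1oc2cc(OC)ccc2c(=O)c1-c1ccc2OC(C)(C)C=Cc2c1O | intermediate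
22 | methyl 7-methoxy-3-(5-methoxy-2,2-dimethyl-2H-chromen-6-yl)-4-oxo-4H-chromene-2-carboxylate | COC(=O)c1oc2cc(OC)ccc2c(=O)c1-c1ccc2OC(C)(C)C=Cc2c1OC | intermediate
23 | 7-methoxy-3-(5-methoxy-2,2-dimethyl-2H-chromen-6-yl)-4-oxo-4H-chromene-2-carboxylic acid | OC(=O)c1oc2cc(OC)ccc2c(=O)c1-c1ccc2OC(C)(C)C=Cc2c1OC | intermediate
24 | 7-methoxy-3-(5-methoxy-2,2-dimethyl-2H-chromen-6-yl)-4H-chromen-4-one | COc1ccc2c(=O)c(-c3ccc4c(c3OC)C=CC(C)(C)O4)coc2c1 | target

**Step count and least certain steps**

Total step count: 12. Longest linear sequence: 11 steps (steps 2 to 12, from 6 and 7). Acid 5 is made in one step and joins in step 8.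

Step 9 (key step). The arylpalladium intermediate may insert the chromone C2=C3 bond in the 5-exo sense and end as a palladium enolate that cannot turn over. It may also be reduced with loss of iodine. The activated aryl ester may be cleaved by carbonate or pivalate at 110 °C before the slow rotation into the s-cis ester conformer allows C–H palladation.
Fallback: an intermolecular Suzuki–Miyaura coupling that sets out from 17 and from 1 and rejoins the route at 24.
- Iodophenol 17 would be O-methylated (MeI, K2CO3, acetone) to 6-iodo-5-methoxy-2,2-dimethyl-2H-chromene F1.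
- F1 would be borylated (B2pin2, PdCl2(dppf), KOAc, 1,4-dioxane, 80 °C) to the pinacol boronate F2.
- Acetophenone 1 would be condensed with N,N-dimethylformamide dimethyl acetal to the enaminone F3.
- Iodine in chloroform would close F3 to 3-iodo-7-methoxy-4H-chromen-4-one F4.
- Coupling of F2 with F4 (PdCl2(dppf), aqueous Na2CO3, DME, 80 °C) would give 24 directly.

Step 6. Lithiation may not be confined to C6. Deprotonation at C8 next to the ring oxygen, or addition of butyllithium to the styrene-type double bond, would lower the selectivity.
Fallback: a stronger directing group, setting out from 13 and rejoining at 17.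
- Chromenol 13 would be acylated (ClCONEt2, K2CO3, MeCN) to 2,2-dimethyl-2H-chromen-5-yl diethylcarbamate F5.
- Lithiation ortho to the carbamate at −78 °C (s-BuLi, TMEDA, THF) and an iodine quench would give 6-iodo-2,2-dimethyl-2H-chromen-5-yl diethylcarbamate F6.
- Hydrolysis of F6 (NaOH, EtOH, reflux) would return 17.

Step 10. Methoxide may add to C2 of the pyranone instead of the lactone carbonyl. Ring C would then open and methyl iodide would trap the ring A phenoxide. Alternatively, methylation of the C2' phenoxide in methanol may be slow enough for the lactone to close again on work-up.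
Fallback: hydroxide opening and aprotic methylation, setting out from 20 and rejoining at 22.
- Lactone 20 would be opened with LiOH in THF–H2O at 0 °C to 3-(5-hydroxy-2,2-dimethyl-2H-chromen-6-yl)-7-methoxy-4-oxo-4H-chromene-2-carboxylic acid F7.
- F7 would be kept as its dilithium salt and not acidified. Its carboxylate shields C2 from further attack.
- After evaporation, exhaustive methylation (MeI, K2CO3, DMF) would give 22.

Step 12. Loss of carbon dioxide may be slow and call for temperatures at which ring D opens electrocyclically and isomerises by hydrogen shift.
Fallback: degradation and one-carbon re-closure, setting out from 23 and rejoining at 24.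
- Hot aqueous ethanolic KOH would open ring C of 23 and cleave the resulting α,γ-diketo acid to 1-(2-hydroxy-4-methoxyphenyl)-2-(5-methoxy-2,2-dimethyl-2H-chromen-6-yl)ethan-1-one F8.
- N,N-Dimethylformamide dimethyl acetal in toluene at 90 °C would convert F8 into 3-(dimethylamino)-1-(2-hydroxy-4-methoxyphenyl)-2-(5-methoxy-2,2-dimethyl-2H-chromen-6-yl)prop-2-en-1-one F9.
- F9 would cyclise with loss of dimethylamine to 24.

Step 4. The selenenic acid set free may add back to the electron-rich phenol or to the ring D olefin, and any excess oxidant may attack the new phenol.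
Fallback: a selenium-free dehydrogenation, setting out from 9 and rejoining at 13.
- Ketone 9 would be converted (LiN(iPr)2, Me3SiCl, THF, −78 °C) into [(2,2-dimethyl-7,8-dihydro-2H-chromen-5-yl)oxy]trimethylsilane F10.
- Saegusa–Ito oxidation of F10 with Pd(OAc)2 in MeCN would give dienone 12, which tautomerises to 13.

**Further compounds**

F1 | step 9 | 6-iodo-5-methoxy-2,2-dimethyl-2H-chromene | COc1c(I)ccc2OC(C)(C)C=Cc12
F2 | step 9 | 2-(5-methoxy-2,2-dimethyl-2H-chromen-6-yl)-4,4,5,5-tetramethyl-1,3,2-dioxaborolane | COc1c(B3OC(C)(C)C(C)(C)O3)ccc2OC(C)(C)C=Cc12
F3 | step 9 | (E)-3-(dimethylamino)-1-(2-hydroxy-4-methoxyphenyl)prop-2-en-1-one | CN(C)/C=C/C(=O)c1ccc(OC)cc1O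
F4 | step 9 | 3-iodo-7-methoxy-4H-chromen-4-one | COc1ccc2c(=O)c(I)coc2c1
F5 | step 6 | 2,2-dimethyl-2H-chromen-5-yl diethylcarbamate | CCN(CC)C(=O)Oc1cccc2OC(C)(C)C=Cc12
F6 | step 6 | 6-iodo-2,2-dimethyl-2H-chromen-5-yl diethylcarbamate | CCN(CC)C(=O)Oc1c(I)ccc2OC(C)(C)C=Cc12
F7 | step 10 | 3-(5-hydroxy-2,2-dimethyl-2H-chromen-6-yl)-7-methoxy-4-oxo-4H-chromene-2-carboxylic acid | OC(=O)c1oc2cc(OC)ccc2c(=O)c1-c1ccc2OC(C)(C)C=Cc2c1O
F8 | step 12 | 1-(2-hydroxy-4-methoxyphenyl)-2-(5-methoxy-2,2-dimethyl-2H-chromen-6-yl)ethan-1-one | COc1ccc(C(=O)Cc2ccc3OC(C)(C)C=Cc3c2OC)c(O)c1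
F9 | step 12 | 3-(dimethylamino)-1-(2-hydroxy-4-methoxyphenyl)-2-(5-methoxy-2,2-dimethyl-2H-chromen-6-yl)prop-2-en-1-one (double-bond geometry not fixed) | COc1ccc(C(=O)C(=CN(C)C)c2ccc3OC(C)(C)C=Cc3c2OC)c(O)c1
F10 | step 4 | [(2,2-dimethyl-7,8-dihydro-2H-chromen-5-yl)oxy]trimethylsilane | CC1(C)C=CC2=C(CCC=C2O[Si](C)(C)C)O1
A1 | alternative 1 | 2,2-dimethyl-7,8-dihydro-2H-chromen-5(6H)-one | CC1(C)C=CC2=C(CCCC2=O)O1
A2 | alternative 1 | 3-iodo-7-methoxy-4H-chromen-4-one | COc1ccc2c(=O)c(I)coc2c1
A3 | alternative 1 | 6-(7-methoxy-4-oxo-4H-chromen-3-yl)-2,2-dimethyl-7,8-dihydro-2H-chromen-5(6H)-one (racemic) | COc1ccc2c(=O)c(C3CCC4=C(C=CC(C)(C)O4)C3=O)coc2c1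
A4 | alternative 2 | (E)-1-diazo-4-(7-methoxy-4-oxo-4H-chromen-3-yl)but-3-en-2-one | COc1ccc2c(=O)c(/C=C/C(=O)C=[N+]=[N-])coc2c1
A5 | alternative 2 | triisopropyl[(5-methylhex-4-en-1-yn-1-yl)oxy]silane | CC(C)=CCC#CO[Si](C(C)C)(C(C)C)C(C)C
A6 | alternative 2 | 3-[2-hydroxy-3-(3-methylbut-2-enyl)-4-(triisopropylsilyloxy)phenyl]-7-methoxy-4H-chromen-4-one | COc1ccc2c(=O)c(-c3ccc(O[Si](C(C)C)(C(C)C)C(C)C)c(CC=C(C)C)c3O)coc2c1
A7 | alternative 3 | 2-hydroxy-4-methoxybenzaldehyde | COc1ccc(C=O)c(O)c1
A8 | alternative 3 | [(5-methoxy-2,2-dimethyl-2H-chromen-6-yl)ethynyl]trimethylsilane | COc1c(C#C[Si](C)(C)C)ccc2OC(C)(C)C=Cc12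
A9 | alternative 3 | 7-methoxy-3-(5-methoxy-2,2-dimethyl-2H-chromen-6-yl)-2-(trimethylsilyl)-4H-chromen-4-one | COc1ccc2c(=O)c(-c3ccc4c(c3OC)C=CC(C)(C)O4)c([Si](C)(C)C)oc2c1
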